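(The constants come from no measurement; what happens was integrated by code.)

Slowness first: before asking how much target a flask can hold, we ask whether it has the time to fill.

the same everywhere: starting material 10 mM; reagent 0.800 equiv; second substrate 0.200 equiv; time 15 s

| flask | temperature |
|---|---|
| maple | 70 °C |
| ash | 20 °C |
| birch | −5 °C |
| elm | 45 °C |

    starting material + reagent ⇌ target (K1 = 116 L mol⁻¹, k1 = 87.4 L mol⁻¹ s⁻¹, Ea1 = 48.0 kJ mol⁻¹, ΔH1 = −24.0 kJ mol⁻¹)
    second substrate + reagent → second product (k2 = 1030 L mol⁻¹ s⁻¹, Ea2 = 47.0 kJ mol⁻¹)
    starting material + second substrate → cross product (k3 = 209 L mol⁻¹ s⁻¹, Ea3 = 44.0 kJ mol⁻¹)
    reagent + target ⇌ idle adduct, settled at all times (K4 = 47.6 L mol⁻¹, ΔH4 = −83.0 kJ mol⁻¹)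
    starting material → decomposition product (k5 = 1.90 × 10⁻⁴ s⁻¹, Ea5 = 113 kJ mol⁻¹)
    (constants at 70 °C)

- what is said of target includes idle adduct
- at 70 °C the constants are as listed, elsewhere as the activation energies and enthalpies make them

* the flask with the highest amount of target, in percent of the starting material charged ("all alike" if they lie within 1.5 percentage points) (maple / ash / birch / elm / all alike)
* final target, as a percentage of the starting material charged, in maple
* final target, as a percentage of the starting material charged, in ash
* final target, as a percentage of the starting material charged, in birch
* final target, as a percentage of the starting material charged, in elm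

Activation energy carries the listed rate constant of the step that makes target to each temperature, giving k(T). With reagent held at its charged amount, that step becomes pseudo-first-order, and we take the reciprocal of k(T) times the reagent concentration. In birch this is 158 s: the filling time, in which the starting rate would pass the whole charge of starting material into target. While the fraction y of that charge made into target stays small, y is about t/τ.

τ = 1/(k(T) × reagent charged)
maple 1.43 s, elm 5.36 s, ash 25.2 s, birch 158 s

The 15 s allowed is longer than the filling time in maple and in elm, but shorter in ash and far shorter in birch. So we expect thermodynamic control in the first two flasks and kinetic control in birch.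

Balance sets a ceiling, which rises as the flask cools. With K(T) from the enthalpy and reagent at its charge, the ceiling is the fraction Kc/(1 + Kc):

maple 48.1%, elm 64.3%, ash 79.6%, birch 90.7%

We score each flask by the lower of its ceiling and its filled share, 1 − exp(−t/τ). This is crude and serves for ranking, and it picks elm.

For birch we commit to a figure. The second substrate is charged at a quarter of the reagent, and just after the start of birch it uses reagent 2.6 times as fast as the forward step to target does. We book that quarter as a rough allowance of our own for losses along the way, not as reagent gone from the start:

y ≈ (t/τ) × (1 − second substrate charge/reagent charge) = 7.12%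

We reckon no figure for the other flasks.

The forecast names elm and gives maple 28.5% (27% to 30%), ash 23.5% (21% to 26%), birch 7.1% (6% to 8.5%) and elm 34.5% (32.5% to 36.5%). It puts elm ahead of maple “because the cooler flask favours both target and idle adduct”.

The simulation gives elm as the highest: maple 28.6%, ash 23.5%, birch 7.25%, elm 34.7%.

Birch read at 40 s instead of 15 s keeps its filling time of 158 s, so t/τ grows to 25.3%. By then the readings show reagent at 46% of its charge and starting material at 80%, so we replace the booked quarter with the mean share of each over the run:

y ≈ (t/τ) × mean reagent share × mean starting material share = 16.6%

That later birch flask holds target, idle adduct counted, at 14.7%.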